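## The problem

The target **21** is a C19 chain, numbered from C1 (pentyl CH3) to C19 (vinyl CH2), folded into one tetrahydrofuran ring by an ether oxygen O1 between C6 and C9. C7 carries a free hydroxyl, C10 a tetradecanoate ester, and C18=C19 is a terminal alkene. Reading the SMILES gives 6S,7S,9R,10R: pentyl (C6) and hydroxyl (C7) are cis on the ring, the C9 side chain is trans to both, and C10 is threo to C9.

C7 can direct an incoming group at the adjacent C6, and C9 can direct addition to a carbonyl at C10. C7 and C9 are separated by the C8 methylene and cannot set each other, so this pair should come from a source in which the relationship is already fixed.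

The terminal alkene rules out hydrogenation, ozonolysis and metathesis once it is in place, so every alkene-consuming operation must come before the C11–C19 chain is attached. The ester does not tolerate strong base or excess organometallics. The two secondary oxygens O7 and O10 must stay differentiated to the end so that only O10 is acylated.

The enabling feature is that C7 and C9 are both oxygenated, one carbon apart, and each is flanked by a further oxygen-bearing carbon (C6, C10). Joining C6 to C10 by a double bond turns the segment C6–C10 into cis-cyclopent-4-ene-1,3-diol. Cleaving that alkene returns C6 and C10 as carbonyls, and of these only C6 lies within reach of the C9 oxygen.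

## Retrosynthesis

**Ester and silyl ether.** Target **21** is traced to silyl ether **20** and then to alcohol **18** plus tetradecanoic acid **19**, cutting the O10–acyl bond. Acylating last keeps the ester away from the Grignard reagent and the methanolyses. The silyl group on O7 guarantees that only O10 is esterified. The forward steps need only a carbodiimide coupling and a fluoride desilylation mild enough to leave the ester in place.

**C10–C11.** Alcohol **18** is cut between C10 and C11 into aldehyde **15** and the Grignard reagent **17** of 9-bromonon-1-ene **16**. This cut brings the whole alkene-bearing chain in one piece after all hydrogenation is done. A cut at C9–C10 would require a chiral C10 nucleophile. The forward addition must be threo-selective; the ring oxygen α to the aldehyde allows a magnesium chelate, which delivers the nucleophile to the face that gives 10R.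

**Pentyl chain and C10 oxidation level.** Aldehyde **15** comes from alcohol **14**, which comes from acetate **13**. The saturated pentyl chain of **13** is traced through pentenyl compound **12** to the C-allyl compound **10** and (E)-hex-3-ene **11**, a cross-metathesis that forms C3=C4. This two-carbon extension is shorter than hydroboration followed by alkylation or ozonolysis followed by Wittig reaction, and the acetate on O10 survives it.

**C5–C6.** Compound **10** is cut at C5–C6 into anomeric acetate **8** and allyltrimethylsilane **9**. An oxocarbenium ion at C6 is the natural reactive form of a lactol carbon, and its facial preference is set by the adjacent C7 silyloxy group. The alternative of adding a pentyl organometallic to a C6 lactone and reducing the hemiketal would place hydride, not carbon, cis to O7. The forward reaction must deliver the allyl group cis to O7 and trans to the C9 substituent.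

**Adjustment of C10.** Diacetate **8** comes from lactol diol **7** by acetylation, and **7** from lactol aldehyde **6** by reduction of the free C10 aldehyde. This costs a reduction and a later reoxidation, but it removes the only electrophile that would compete with C6 under Lewis acid.

**C6=C10 (key cut).** Lactol aldehyde **6** is reconnected between C6 and C10 to give (1R,4S)-4-(tert-butyldimethylsilyloxy)cyclopent-2-en-1-ol **3**. This removes the heterocycle and both carbonyls in one move and leaves a five-carbon carbocycle with two stereocentres. The forward ozonolysis must cleave one alkene and let the free C9 hydroxyl close onto C6. Differentiation of the two aldehydes follows from silylating only O7.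

**Protecting-group exchange.** Cyclopentenol **3** is obtained from silyl ether acetate **2** and this from the commercial, enzymatically desymmetrised monoacetate **1**. The exchange of acetate for silyl on the opposite oxygen decides which enantiotopic terminus becomes C6.

## Roads not taken

**Alternative 1:** The cut is at C6–C5 and C7–O7 through a temporary cyclobutanone. In the forward direction dichloroketene adds across the C6=C7 enol ether of dihydrofuran A1 to give the cis-fused dichlorocyclobutanone A2. Dechlorination, Baeyer–Villiger insertion at C7, lactone reduction, olefination and saturation would then supply the C7 oxygen and the pentyl chain.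
- Merits: the cis relationship of the C6 carbon substituent and the C7 oxygen is enforced by the ring fusion. This is a firmer guarantee than the stereoelectronic bias that the chosen plan relies on at C6.
- Weak points: A1 must already carry C9 and C10, which have to be made separately. Facial control comes only from the remote C9 substituent on a nearly flat ring. The terminal alkene is present during ketene generation and peracid oxidation, and the late C3=C4 alkene cannot be saturated selectively beside it. The terminal alkene would therefore have to be masked, and the sequence after A2 is long.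
- Comparison: the chosen plan buys C7 and C9 together and never exposes the terminal alkene to an alkene-consuming reagent, but it has weaker intrinsic control of the C6/C7 relationship.

**Alternative 2:** The cut is at O1–C9 and C10–O. In the forward direction Re2O7 with (CF3CO)2O converts the C6 hydroxyl of dienol A3 into a perrhenate ester that adds syn across the (E)-C9=C10 alkene. This gives the trans ring and the threo carbinol in A4, which is the same substance as **18**.
- Merits: two stereocentres and the ring form in one step, the redox detour at C10 disappears, and only acylation and desilylation remain. This road is probably shorter and more convergent than the chosen one.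
- Weak points: A3 is an acyclic syn-diol whose two secondary hydroxyls must be differentiated and which also needs a defined E-alkene, so three stereo-elements require asymmetric synthesis. The trans selectivity of perrhenate cyclisations is sensitive to oxygen substituents on the tether. The silyl ether must survive strongly acidic, anhydride-containing conditions.
- Comparison: the chosen plan is longer. It sets against this a single inexpensive building block that supplies C7 and C9 with assured absolute configuration, and two substrate-controlled steps of well-understood sense.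

**Alternative 3:** The cut is at O1–C6 and C5–C6. In the forward direction Cu(acac)2 decomposes diazoketone A5 to a copper carbenoid at C6. The allyl ether oxygen on C9 captures it as a five-membered oxonium ylide, and a [2,3]-shift moves the allyl group from O1 to C6 to give furanone A6. Hydride reduction of the C7 ketone from the face opposite the allyl group would then set the cis alcohol.
- Merits: ring and C5–C6 bond form catalytically with the 2,5-trans relationship, and the later ketone reduction is a reliable way to the 2,3-cis alcohol. On the C6/C7 pair this is likely more robust than the C-allylation of the chosen plan.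
- Weak points: A5 requires diazomethane chemistry and already contains C9 and C10. Three orthogonal protecting groups are needed (allyl, 4-methoxybenzyl, silyl). The terminal alkene must be generated at the end from the C19 silyl ether, so the endgame is long.
- Comparison: the chosen plan uses one silyl group and two transient acetates and avoids diazo compounds. It accepts a C6-forming step whose selectivity rests on the inside-attack preference of a five-membered oxocarbenium ion.

Key step: step 3

Remark on the chemistry: backbone numbering C1–C19 with O1 between C6 and C9 is used throughout. Lactols **6**, **7** and **8** are carried as anomeric mixtures because the anomeric centre is erased in step 6.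

## Route

Step 1
Reactants: 1 (1S,4R)-cis-4-acetoxycyclopent-2-en-1-ol
Product: 2 (1R,4S)-4-[(tert-butyldimethylsilyl)oxy]cyclopent-2-en-1-yl acetate
Conditions: TBSCl, imidazole, DMF, 0 °C to rt
Reagents that add atoms: tert-butyldimethylsilyl chloride, CC(C)(C)[Si](C)(C)Cl
Why: Standard silylation of a secondary allylic alcohol; the acetate is untouched and no stereocentre is involved.

Step 2
Reactants: 2 (1R,4S)-4-[(tert-butyldimethylsilyl)oxy]cyclopent-2-en-1-yl acetate
Product: 3 (1R,4S)-4-[(tert-butyldimethylsilyl)oxy]cyclopent-2-en-1-ol
Conditions: K2CO3 (cat.), MeOH, 0 °C to rt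
Reagents that add atoms: none
Why: Zemplén-type transesterification removes the acetate while the silyl ether is stable to carbonate in methanol; the mild base should not induce silyl migration between the cis oxygens, which would erode enantiopurity.

Step 3
Reactants: 3 (1R,4S)-4-[(tert-butyldimethylsilyl)oxy]cyclopent-2-en-1-ol
Product: 6 (2R,4S)-4-[(tert-butyldimethylsilyl)oxy]-5-hydroxyoxolane-2-carbaldehyde (anomeric mixture), via secondary ozonide 4 (not isolated), via open-chain hydroxy dialdehyde 5 (not isolated)
Conditions: O3, CH2Cl2, −78 °C; then PPh3, −78 °C to rt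
Reagents that add atoms: ozone, O=[O+][O-]
Why: Ozone adds to the only C=C bond of 3 by 1,3-dipolar cycloaddition; the primary ozonide fragments and recombines to the secondary ozonide 4 (a carbonyl oxide on C6 may instead be trapped by the C9 hydroxyl), and PPh3 reduces the peroxide to the two aldehydes of 5. The C9 hydroxyl is γ to the C6 carbonyl and adds to it in a 5-exo-trig hemiacetalisation that closes the oxolane ring (O1–C6). The same hydroxyl is α to C10 and cannot cyclise there, and O7, which could reach C10, is blocked as its silyl ether, so C10 remains a free aldehyde. The reaction type is the known ozonolysis of a hydroxy-substituted cycloalkene with lactol formation in the flask, which remodels a carbocycle into a furanose. C7 and C9 are not touched and keep the configuration of 3; the anomeric carbon C6 forms as a mixture, which is of no consequence because it is erased in step 6. The selectivity required is site differentiation of the two new carbonyls, secured by the single silyl group on O7, and retention of the α-stereocentre C9, secured by the neutral reductive work-up at low temperature.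

Step 4
Reactants: 6 (2R,4S)-4-[(tert-butyldimethylsilyl)oxy]-5-hydroxyoxolane-2-carbaldehyde
Product: 7 (3S,5R)-3-[(tert-butyldimethylsilyl)oxy]-5-(hydroxymethyl)oxolan-2-ol (anomeric mixture)
Conditions: NaBH4 (limiting), MeOH–CH2Cl2, −78 °C; then AcOH
Reagents that add atoms: none
Why: Chemoselective borohydride reduction; the free α-alkoxy aldehyde is reduced at low temperature much faster than the lactol, which must first open to its aldehyde form.

Step 5
Reactants: 7 (3S,5R)-3-[(tert-butyldimethylsilyl)oxy]-5-(hydroxymethyl)oxolan-2-ol
Product: 8 [(2R,4S)-5-acetoxy-4-[(tert-butyldimethylsilyl)oxy]oxolan-2-yl]methyl acetate (anomeric mixture)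
Conditions: Ac2O, pyridine, DMAP (cat.), CH2Cl2, 0 °C to rt
Reagents that add atoms: acetic anhydride, CC(=O)OC(C)=O
Why: Routine acetylation of the primary alcohol and the lactol hydroxyl gives an anomeric leaving group at C6 and protection at O10 in one operation.

Step 6
Reactants: 8 [(2R,4S)-5-acetoxy-4-[(tert-butyldimethylsilyl)oxy]oxolan-2-yl]methyl acetate; 9 allyltrimethylsilane
Product: 10 [(2R,4S,5S)-4-[(tert-butyldimethylsilyl)oxy]-5-(prop-2-en-1-yl)oxolan-2-yl]methyl acetate
Conditions: BF3·OEt2, CH2Cl2, −78 to −40 °C
Reagents that add atoms: none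
Why: Hosomi–Sakurai-type C-glycosylation of a furanosyl acetate; the C6 oxocarbenium ion adopts the envelope with the C7 silyloxy group pseudoequatorial and is attacked from the inside face, so the allyl group enters cis to O7 and anti to the C9 acetoxymethyl group, setting C6 as S. The non-participating silyl ether on O7 avoids the 1,2-trans outcome that an ester would impose.

Step 7
Reactants: 10 [(2R,4S,5S)-4-[(tert-butyldimethylsilyl)oxy]-5-(prop-2-en-1-yl)oxolan-2-yl]methyl acetate; 11 (E)-hex-3-ene
Product: 12 [(2R,4S,5S)-4-[(tert-butyldimethylsilyl)oxy]-5-(pent-2-en-1-yl)oxolan-2-yl]methyl acetate (E/Z mixture)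
Conditions: 11 (excess), second-generation Grubbs catalyst (H2IMes)(PCy3)Cl2Ru=CHPh (cat.), CH2Cl2, 40 °C
Reagents that add atoms: none
Why: Cross-metathesis of a terminal alkene with an excess of a symmetrical internal alkene transfers a propylidene unit and releases but-1-ene; alkene geometry is irrelevant because the bond is saturated next.

Step 8
Reactants: 12 [(2R,4S,5S)-4-[(tert-butyldimethylsilyl)oxy]-5-(pent-2-en-1-yl)oxolan-2-yl]methyl acetate
Product: 13 [(2R,4S,5S)-4-[(tert-butyldimethylsilyl)oxy]-5-pentyloxolan-2-yl]methyl acetate
Conditions: H2 (1 atm), 10% Pd/C, EtOAc, rt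
Reagents that add atoms: none
Why: Heterogeneous hydrogenation of an isolated disubstituted alkene; acetate, silyl ether and ring are inert in a non-protic solvent, and no other alkene is present yet.

Step 9
Reactants: 13 [(2R,4S,5S)-4-[(tert-butyldimethylsilyl)oxy]-5-pentyloxolan-2-yl]methyl acetate
Product: 14 [(2R,4S,5S)-4-[(tert-butyldimethylsilyl)oxy]-5-pentyloxolan-2-yl]methanol
Conditions: K2CO3, MeOH, rt
Reagents that add atoms: none
Why: Methanolysis of a primary acetate; the secondary silyl ether is stable to these conditions.

Step 10
Reactants: 14 [(2R,4S,5S)-4-[(tert-butyldimethylsilyl)oxy]-5-pentyloxolan-2-yl]methanol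
Product: 15 (2R,4S,5S)-4-[(tert-butyldimethylsilyl)oxy]-5-pentyloxolane-2-carbaldehyde
Conditions: Dess–Martin periodinane, CH2Cl2, 0 °C to rt
Reagents that add atoms: none
Why: Dess–Martin oxidation of a primary alcohol under non-basic conditions, chosen so that the α-stereocentre C9 of the aldehyde is not epimerised; the aldehyde is used directly.

Step 11
Reactants: 15 (2R,4S,5S)-4-[(tert-butyldimethylsilyl)oxy]-5-pentyloxolane-2-carbaldehyde; 16 9-bromonon-1-ene
Product: 18 (1R)-1-[(2R,4S,5S)-4-[(tert-butyldimethylsilyl)oxy]-5-pentyloxolan-2-yl]dec-9-en-1-ol, via non-8-en-1-ylmagnesium bromide 17 (not isolated)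
Conditions: 16, Mg, Et2O, rt; then 15, MgBr2·OEt2, CH2Cl2, −78 °C; aqueous work-up
Reagents that add atoms: none
Why: Cram-chelate Grignard addition to an α-alkoxy aldehyde; magnesium bridges the carbonyl oxygen and ring oxygen O1, and the nucleophile attacks C10 from the face of H9, which gives the threo (10R) carbinol. This reaction type is established for oxolane-2-carbaldehydes.

Step 12
Reactants: 18 (1R)-1-[(2R,4S,5S)-4-[(tert-butyldimethylsilyl)oxy]-5-pentyloxolan-2-yl]dec-9-en-1-ol; 19 tetradecanoic acid (myristic acid)
Product: 20 (1R)-1-[(2R,4S,5S)-4-[(tert-butyldimethylsilyl)oxy]-5-pentyloxolan-2-yl]dec-9-en-1-yl tetradecanoate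
Conditions: DCC, DMAP (cat.), CH2Cl2, 0 °C to rt
Reagents that add atoms: none
Why: Steglich esterification of the only free hydroxyl; O7 is silylated, so acylation is confined to O10, and C10 reacts with retention.

Step 13
Reactants: 20 (1R)-1-[(2R,4S,5S)-4-[(tert-butyldimethylsilyl)oxy]-5-pentyloxolan-2-yl]dec-9-en-1-yl tetradecanoate
Product: 21 (1R)-1-[(2R,4S,5S)-4-hydroxy-5-pentyloxolan-2-yl]dec-9-en-1-yl tetradecanoate (target)
Conditions: HF·pyridine, THF–pyridine, 0 °C to rt
Reagents that add atoms: none
Why: Fluoride desilylation buffered with pyridine removes the secondary silyl ether without cleaving the ester or touching the alkene; O7 and O10 are trans across the ring and four atoms apart, so acyl migration is not expected.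

## Compound list

1 | (1S,4R)-cis-4-acetoxycyclopent-2-en-1-ol | CC(=O)O[C@H]1C=C[C@@H](O)C1 | starting material
2 | (1R,4S)-4-[(tert-butyldimethylsilyl)oxy]cyclopent-2-en-1-yl acetate | CC(=O)O[C@H]1C=C[C@@H](O[Si](C)(C)C(C)(C)C)C1 | intermediate
3 | (1R,4S)-4-[(tert-butyldimethylsilyl)oxy]cyclopent-2-en-1-ol | O[C@H]1C=C[C@@H](O[Si](C)(C)C(C)(C)C)C1 | intermediate
4 | secondary ozonide, (2R,4S)-4-[(tert-butyldimethylsilyl)oxy]-6,7,8-trioxabicyclo[3.2.1]octan-2-ol (mixture at the bridgeheads) | O[C@@H]1C[C@H](O[Si](C)(C)C(C)(C)C)C2OOC1O2 | intermediate (not isolated)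
5 | (2S,4R)-2-[(tert-butyldimethylsilyl)oxy]-4-hydroxypentanedial | O=C[C@H](O)C[C@H](O[Si](C)(C)C(C)(C)C)C=O | intermediate (not isolated)
6 | (2R,4S)-4-[(tert-butyldimethylsilyl)oxy]-5-hydroxyoxolane-2-carbaldehyde (anomeric mixture) | O=C[C@H]1C[C@H](O[Si](C)(C)C(C)(C)C)C(O)O1 | intermediate
7 | (3S,5R)-3-[(tert-butyldimethylsilyl)oxy]-5-(hydroxymethyl)oxolan-2-ol (anomeric mixture) | OC[C@H]1C[C@H](O[Si](C)(C)C(C)(C)C)C(O)O1 | intermediate
8 | [(2R,4S)-5-acetoxy-4-[(tert-butyldimethylsilyl)oxy]oxolan-2-yl]methyl acetate (anomeric mixture) | CC(=O)OC[C@H]1C[C@H](O[Si](C)(C)C(C)(C)C)C(OC(C)=O)O1 | intermediate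
9 | allyltrimethylsilane | C=CC[Si](C)(C)C | starting material
10 | [(2R,4S,5S)-4-[(tert-butyldimethylsilyl)oxy]-5-(prop-2-en-1-yl)oxolan-2-yl]methyl acetate | CC(=O)OC[C@H]1C[C@H](O[Si](C)(C)C(C)(C)C)[C@H](CC=C)O1 | intermediate
11 | (E)-hex-3-ene | CC/C=C/CC | starting material
12 | [(2R,4S,5S)-4-[(tert-butyldimethylsilyl)oxy]-5-(pent-2-en-1-yl)oxolan-2-yl]methyl acetate (E/Z mixture) | CC(=O)OC[C@H]1C[C@H](O[Si](C)(C)C(C)(C)C)[C@H](CC=CCC)O1 | intermediate
13 | [(2R,4S,5S)-4-[(tert-butyldimethylsilyl)oxy]-5-pentyloxolan-2-yl]methyl acetate | CC(=O)OC[C@H]1C[C@H](O[Si](C)(C)C(C)(C)C)[C@H](CCCCC)O1 | intermediate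
14 | [(2R,4S,5S)-4-[(tert-butyldimethylsilyl)oxy]-5-pentyloxolan-2-yl]methanol | OC[C@H]1C[C@H](O[Si](C)(C)C(C)(C)C)[C@H](CCCCC)O1 | intermediate
15 | (2R,4S,5S)-4-[(tert-butyldimethylsilyl)oxy]-5-pentyloxolane-2-carbaldehyde | O=C[C@H]1C[C@H](O[Si](C)(C)C(C)(C)C)[C@H](CCCCC)O1 | intermediate
16 | 9-bromonon-1-ene | C=CCCCCCCCBr | starting material
17 | non-8-en-1-ylmagnesium bromide | C=CCCCCCCC[Mg]Br | intermediate (not isolated)
18 | (1R)-1-[(2R,4S,5S)-4-[(tert-butyldimethylsilyl)oxy]-5-pentyloxolan-2-yl]dec-9-en-1-ol | C=CCCCCCCC[C@@H](O)[C@H]1C[C@H](O[Si](C)(C)C(C)(C)C)[C@H](CCCCC)O1 | intermediate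
19 | tetradecanoic acid (myristic acid) | CCCCCCCCCCCCCC(=O)O | starting material
20 | (1R)-1-[(2R,4S,5S)-4-[(tert-butyldimethylsilyl)oxy]-5-pentyloxolan-2-yl]dec-9-en-1-yl tetradecanoate | C=CCCCCCCC[C@@H](OC(=O)CCCCCCCCCCCCC)[C@H]1C[C@H](O[Si](C)(C)C(C)(C)C)[C@H](CCCCC)O1 | intermediate
21 | (1R)-1-[(2R,4S,5S)-4-hydroxy-5-pentyloxolan-2-yl]dec-9-en-1-yl tetradecanoate | C=CCCCCCCC[C@@H](OC(=O)CCCCCCCCCCCCC)[C@H]1C[C@H](O)[C@H](CCCCC)O1 | target

## Step count and least certain steps

Total: 13 steps. Longest linear sequence: 13 steps, from **1** to **21**; building blocks **9**, **11**, **16** and **19** are commercial and enter directly.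

**Step 3 (key step).**
- Risk: the carbonyl oxide next to the free C9 hydroxyl may fragment with loss of C10 (anomalous ozonolysis of an allylic alcohol). The lactol aldehyde may also hydrate, oligomerise or epimerise at C9 during isolation, because it is an α-alkoxy aldehyde beside a latent second aldehyde.
- Fallback: this sets out from **3** and returns at **7**, moving the differentiation of the two termini from the lactol to an acetonide.
  - Ozonolysis in CH2Cl2–MeOH with borohydride work-up gives (2R,4S)-4-[(tert-butyldimethylsilyl)oxy]pentane-1,2,5-triol F1.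
  - 2,2-Dimethoxypropane with pyridinium 4-toluenesulfonate ties up the vicinal C9/C10 diol as (2S)-2-[(tert-butyldimethylsilyl)oxy]-3-[(4R)-2,2-dimethyl-1,3-dioxolan-4-yl]propan-1-ol F2.
  - Dess–Martin oxidation of the remaining C6 alcohol gives (2S)-2-[(tert-butyldimethylsilyl)oxy]-3-[(4R)-2,2-dimethyl-1,3-dioxolan-4-yl]propanal F3.
  - Brief mild aqueous acid removes the acetonide, and the C9 hydroxyl closes onto C6 to give **7**.

**Step 4.**
- Risk: over-reduction through the ring-opened form of the lactol, which would consume the C6 carbonyl as well, since both carbonyls are aldehydes at equilibrium.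
- Fallback: this sets out from **6** and returns at **8**, masking the lactol before the hydride is added.
  - Acetylation of the lactol hydroxyl gives (3S,5R)-3-[(tert-butyldimethylsilyl)oxy]-5-formyloxolan-2-yl acetate F4.
  - Borohydride reduction of its only carbonyl gives (3S,5R)-3-[(tert-butyldimethylsilyl)oxy]-5-(hydroxymethyl)oxolan-2-yl acetate F5.
  - Acetylation of the primary alcohol gives **8**.

**Step 6.**
- Risk: erosion of facial selectivity at the oxocarbenium ion, because a bulky silyloxy group may be a weaker director than an alkyl ether and there is no second ring substituent next to it. Partial loss of the silyl group to the Lewis acid is also possible.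
- Fallback: this sets out from **8** and returns at **13**, replacing the silyl ether by a benzyl ether, the best-documented 1,2-cis director for this reaction.
  - HF·pyridine gives [(2R,4S)-5-acetoxy-4-hydroxyoxolan-2-yl]methyl acetate F6.
  - Benzyl 2,2,2-trichloroacetimidate with catalytic triflic acid gives [(2R,4S)-5-acetoxy-4-(benzyloxy)oxolan-2-yl]methyl acetate F7.
  - Allylation with **9** and BF3·OEt2 gives [(2R,4S,5S)-4-(benzyloxy)-5-(prop-2-en-1-yl)oxolan-2-yl]methyl acetate F8.
  - Cross-metathesis with **11** gives [(2R,4S,5S)-4-(benzyloxy)-5-(pent-2-en-1-yl)oxolan-2-yl]methyl acetate F9.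
  - Hydrogenation over Pd/C saturates the alkene and removes the benzyl group, giving [(2R,4S,5S)-4-hydroxy-5-pentyloxolan-2-yl]methyl acetate F10.
  - TBSOTf with 2,6-lutidine gives **13**.

**Step 11.**
- Risk: incomplete chelation control, with competing Felkin-type attack on the other carbonyl face, or enolisation of the aldehyde by the basic reagent, because the ring oxygen is a hindered, weakly basic chelating site.
- Fallback: this sets out from **15** and returns at **18**, setting C10 by hydride delivery instead of carbanion addition.
  - The addition is run without regard to selectivity, giving **18** mixed with its epimer (1S)-1-[(2R,4S,5S)-4-[(tert-butyldimethylsilyl)oxy]-5-pentyloxolan-2-yl]dec-9-en-1-ol F11.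
  - Dess–Martin oxidation of the mixture gives 1-[(2R,4S,5S)-4-[(tert-butyldimethylsilyl)oxy]-5-pentyloxolan-2-yl]dec-9-en-1-one F12.
  - Reduction with LiBH(s-Bu)3 in THF at −78 °C under Felkin–Anh control gives the threo alcohol **18**.

## Further compounds

F1 | step 3 | (2R,4S)-4-[(tert-butyldimethylsilyl)oxy]pentane-1,2,5-triol | OC[C@H](O)C[C@H](O[Si](C)(C)C(C)(C)C)CO
F2 | step 3 | (2S)-2-[(tert-butyldimethylsilyl)oxy]-3-[(4R)-2,2-dimethyl-1,3-dioxolan-4-yl]propan-1-ol | CC1(C)OC[C@H](O1)C[C@H](O[Si](C)(C)C(C)(C)C)CO
F3 | step 3 | (2S)-2-[(tert-butyldimethylsilyl)oxy]-3-[(4R)-2,2-dimethyl-1,3-dioxolan-4-yl]propanal | CC1(C)OC[C@H](O1)C[C@H](O[Si](C)(C)C(C)(C)C)C=O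
F4 | step 4 | (3S,5R)-3-[(tert-butyldimethylsilyl)oxy]-5-formyloxolan-2-yl acetate (anomeric mixture) | O=C[C@H]1C[C@H](O[Si](C)(C)C(C)(C)C)C(OC(C)=O)O1
F5 | step 4 | (3S,5R)-3-[(tert-butyldimethylsilyl)oxy]-5-(hydroxymethyl)oxolan-2-yl acetate (anomeric mixture) | OC[C@H]1C[C@H](O[Si](C)(C)C(C)(C)C)C(OC(C)=O)O1
F6 | step 6 | [(2R,4S)-5-acetoxy-4-hydroxyoxolan-2-yl]methyl acetate (anomeric mixture) | CC(=O)OC[C@H]1C[C@H](O)C(OC(C)=O)O1
F7 | step 6 | [(2R,4S)-5-acetoxy-4-(benzyloxy)oxolan-2-yl]methyl acetate (anomeric mixture) | CC(=O)OC[C@H]1C[C@H](OCc2ccccc2)C(OC(C)=O)O1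
F8 | step 6 | [(2R,4S,5S)-4-(benzyloxy)-5-(prop-2-en-1-yl)oxolan-2-yl]methyl acetate | CC(=O)OC[C@H]1C[C@H](OCc2ccccc2)[C@H](CC=C)O1
F9 | step 6 | [(2R,4S,5S)-4-(benzyloxy)-5-(pent-2-en-1-yl)oxolan-2-yl]methyl acetate (E/Z mixture) | CC(=O)OC[C@H]1C[C@H](OCc2ccccc2)[C@H](CC=CCC)O1
F10 | step 6 | [(2R,4S,5S)-4-hydroxy-5-pentyloxolan-2-yl]methyl acetate | CC(=O)OC[C@H]1C[C@H](O)[C@H](CCCCC)O1
F11 | step 11 | (1S)-1-[(2R,4S,5S)-4-[(tert-butyldimethylsilyl)oxy]-5-pentyloxolan-2-yl]dec-9-en-1-ol | C=CCCCCCCC[C@H](O)[C@H]1C[C@H](O[Si](C)(C)C(C)(C)C)[C@H](CCCCC)O1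
F12 | step 11 | 1-[(2R,4S,5S)-4-[(tert-butyldimethylsilyl)oxy]-5-pentyloxolan-2-yl]dec-9-en-1-one | C=CCCCCCCCC(=O)[C@H]1C[C@H](O[Si](C)(C)C(C)(C)C)[C@H](CCCCC)O1
A1 | alternative 1 | (2R)-2-[(1R)-1-(4-methoxybenzyloxy)dec-9-en-1-yl]-2,3-dihydrofuran | C=CCCCCCCC[C@@H](OCc1ccc(OC)cc1)[C@H]2CC=CO2
A2 | alternative 1 | cis-fused 7,7-dichloro-3-[(1R)-1-(4-methoxybenzyloxy)dec-9-enyl]-2-oxabicyclo[3.2.0]heptan-6-one, ring fusion anti to the C3 side chain | C=CCCCCCCC[C@@H](OCc1ccc(OC)cc1)[C@H]2C[C@@H]3C(=O)C(Cl)(Cl)[C@@H]3O2
A3 | alternative 2 | (6S,7S,9E)-7-[(tert-butyldimethylsilyl)oxy]nonadeca-9,18-dien-6-ol | CCCCC[C@H](O)[C@@H](O[Si](C)(C)C(C)(C)C)C/C=C/CCCCCCCC=C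
A4 | alternative 2 | (6S,7S,9R,10R)-7-[(tert-butyldimethylsilyl)oxy]-6,9-epoxynonadec-18-en-10-ol (same substance as 18) | C=CCCCCCCC[C@@H](O)[C@H]1C[C@H](O[Si](C)(C)C(C)(C)C)[C@H](CCCCC)O1
A5 | alternative 3 | (4R,5R)-4-(allyloxy)-14-[(tert-butyldiphenylsilyl)oxy]-1-diazo-5-[(4-methoxybenzyl)oxy]tetradecan-2-one | [N-]=[N+]=CC(=O)C[C@@H](OCC=C)[C@H](OCc1ccc(OC)cc1)CCCCCCCCCO[Si](c1ccccc1)(c1ccccc1)C(C)(C)C
A6 | alternative 3 | (2S,5R)-2-allyl-5-[(1R)-1-(4-methoxybenzyloxy)-10-(tert-butyldiphenylsilyloxy)decyl]dihydrofuran-3(2H)-one | CC(C)(C)[Si](c1ccccc1)(c1ccccc1)OCCCCCCCCC[C@@H](OCc1ccc(OC)cc1)[C@H]2CC(=O)[C@H](CC=C)O2
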